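**Assumptions.** The SMILES is read as (2S,4R), which is the 2,4-trans flavan-4-ol (2-Ph and 4-OH on opposite faces). Only reactants, products and atom-donating reagents are numbered; catalysts, ligands, bases and solvents appear under Conditions.

## Retrosynthetic overview

1. C4–OH is set last by a catalyst-controlled CBS reduction of (2S)-flavanone 10, chosen to override the ring's inherent preference for the cis alcohol.
2. The C2 stereocentre and the phenyl ring come from an enantioselective Pd/PyOx conjugate addition of PhB(OH)2 to chromone 8. This replaces the usual chalcone/oxa-Michael route.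
3. The C8 prenyl group is placed by a para-Claisen–Cope relay from the 5-O-prenyl ether (5 → 6), followed by 5-O-methylation.
4. Ring order: the A ring is bought (symmetrical acetophenone 1), the pyranone ring is formed first (step 1), and the phenyl ring is attached intact (step 5).

## Route

**Step 1**
Reactants: 1, 2′,6′-dihydroxy-4′-methoxyacetophenone; 2, N,N-dimethylformamide dimethyl acetal
Product: 3, 5-hydroxy-7-methoxy-4H-chromen-4-one
Conditions: DMF-DMA (2.5 equiv), PhMe, 95 °C; then cat. conc. HCl, CH2Cl2, 40 °C (enaminone not isolated)
Reagents that add atoms: DMF-DMA, COC(OC)N(C)C (supplies the chromone C2–H carbon)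
Why: Enaminone formation at the acetyl CH3 followed by acid-promoted addition–elimination cyclisation (loss of HNMe2) is the standard chromone synthesis, and because the two OH groups of 1 are equivalent only one product is possible; no stereocentre is formed.

**Step 2**
Reactants: 3, 5-hydroxy-7-methoxychromone; 4, prenyl bromide (1-bromo-3-methylbut-2-ene)
Product: 5, 7-methoxy-5-[(3-methylbut-2-en-1-yl)oxy]-4H-chromen-4-one
Conditions: prenyl bromide (1.5 equiv), K2CO3, cat. 18-crown-6, acetone, reflux
Reagents that add atoms: prenyl bromide, CC(C)=CCBr
Why: Williamson O-alkylation of the only phenol (chelated, hence crown ether and reflux) with an SN2-reactive allylic bromide; the chromone is stable to K2CO3.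

**Step 3**
Reactants: 5, 5-O-prenyl chromone
Product: 6, 5-hydroxy-7-methoxy-8-(3-methylbut-2-en-1-yl)-4H-chromen-4-one
Conditions: Eu(fod)3 (10 mol %), NaHCO3, PhCl, 85 °C
Reagents that add atoms: none
Why: Lewis-acid-accelerated aromatic Claisen rearrangement to C6 (1,1-dimethylallyl dienone) followed by Cope shift to C8 and tautomerisation (para-Claisen–Cope), which delivers an unrearranged prenyl group specifically para to the 5-oxygen, as established for 5-O-prenyl flavones and flavanones.

**Step 4**
Reactants: 6, 5-hydroxy-7-methoxy-8-prenylchromone; 7, iodomethane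
Product: 8, 5,7-dimethoxy-8-(3-methylbut-2-en-1-yl)-4H-chromen-4-one
Conditions: MeI (3 equiv), K2CO3, DMF, 40 °C
Reagents that add atoms: iodomethane, CI
Why: Williamson methylation of the chelated 5-OH; prenyl and chromone are inert, and all basic steps are finished before the base-sensitive C2 stereocentre exists.

**Step 5**
Reactants: 8, 5,7-dimethoxy-8-prenylchromone; 9, phenylboronic acid
Product: 10, (2S)-5,7-dimethoxy-8-(3-methylbut-2-en-1-yl)-2-phenylchroman-4-one
Conditions: PhB(OH)2 (2 equiv), Pd(OCOCF3)2 (10 mol %), (R)-t-BuPyOx (12 mol %), NH4PF6 (30 mol %), H2O (5 equiv), ClCH2CH2Cl, 60 °C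
Reagents that add atoms: phenylboronic acid, OB(O)c1ccccc1 (phenyl)
Why: Pd(II)/pyridine-oxazoline enantioselective conjugate addition of an arylboronic acid to a chromone: transmetalation, enantio-determining insertion of C2=C3 into the cationic Ar–Pd(PyOx) species, then protonolysis of the Pd enolate by water under non-basic conditions (no retro-oxa-Michael racemisation). The (R)-ligand is chosen for (2S) by analogy with the (S)-ligand giving (R)-3-aryl-3-methylcyclohexanones, which corresponds to the opposite face.

**Step 6**
Reactants: 10, (2S)-5,7-dimethoxy-8-prenylflavanone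
Product: 11, (2S,4R)-5,7-dimethoxy-8-(3-methylbut-2-en-1-yl)-2-phenylchroman-4-ol (target, 2,4-trans)
Conditions: (S)-Me-CBS (1.0 equiv), catecholborane (2 equiv), PhMe, −78 → −30 °C; MeOH quench, 1 M NaOH wash; chromatography on Et3N-deactivated SiO2
Reagents that add atoms: none (hydride and proton only)
Why: Corey–Bakshi–Shibata reduction: the oxazaborolidine binds the carbonyl lone pair on the CH2 side (the aryl-side lone pair is blocked by the peri 5-OMe) and, as for tetralone and chromanone, the (S)-catalyst gives the (R)-carbinol, so C4 is set by the reagent against the substrate's torsional bias toward cis. Catecholborane at low temperature does not hydroborate the prenyl alkene, and C2 is untouched.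

## Compound list

1 | 2′,6′-dihydroxy-4′-methoxyacetophenone | CC(=O)c1c(O)cc(OC)cc1O | starting material
2 | N,N-dimethylformamide dimethyl acetal | COC(OC)N(C)C | starting material (reagent)
3 | 5-hydroxy-7-methoxy-4H-chromen-4-one | O=C1C=COc2cc(OC)cc(O)c12 | intermediate
4 | prenyl bromide | CC(C)=CCBr | starting material (reagent)
5 | 7-methoxy-5-(prenyloxy)-4H-chromen-4-one | O=C1C=COc2cc(OC)cc(OCC=C(C)C)c12 | intermediate
6 | 5-hydroxy-7-methoxy-8-prenyl-4H-chromen-4-one | O=C1C=COc2c(CC=C(C)C)c(OC)cc(O)c12 | intermediate
7 | iodomethane | CI | starting material (reagent)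
8 | 5,7-dimethoxy-8-prenyl-4H-chromen-4-one | O=C1C=COc2c(CC=C(C)C)c(OC)cc(OC)c12 | intermediate
9 | phenylboronic acid | OB(O)c1ccccc1 | starting material
10 | (2S)-5,7-dimethoxy-8-prenyl-2-phenylchroman-4-one | COc1cc(OC)c2c(c1CC=C(C)C)O[C@H](c1ccccc1)CC2=O | intermediate
11 | (2S,4R)-5,7-dimethoxy-8-prenyl-2-phenylchroman-4-ol | COc1cc(OC)c2c(c1CC=C(C)C)O[C@H](c1ccccc1)C[C@H]2O | target

## Summary

Total steps: 6. Longest linear sequence: 6 (fully linear from 1).

**Three steps most likely to fail, with fallbacks**

1. **Step 5 (asymmetric conjugate arylation).** The 5,7-dialkoxy chromone is a poor acceptor, the prenyl alkene could interact with cationic Pd, and the facial sense is assigned by analogy. Check C2 by CD or optical rotation of 10; if the sense is reversed, use the (S)-ligand.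
   Fallback: give up the catalytic C–C step and resolve instead. Open 8 with aqueous NaOH to 2-hydroxy-4,6-dimethoxy-3-prenylacetophenone, condense with benzaldehyde (Claisen–Schmidt), and cyclise to rac-10. Then run an asymmetric transfer-hydrogenation kinetic resolution with (R,R)-TsDPEN–Ru or –Rh and HCO2H/Et3N, which reduces (2R)-10 to the cis alcohol and leaves (2S)-10.

2. **Step 6 (reduction against the substrate's cis bias).** The diastereomer ratio may be modest or the reaction slow; I expect a separable trans/cis mixture rather than a single isomer.
   Fallback: reduce 10 with NaBH4/MeOH to the cis-(2S,4S) alcohol. Invert C4 by Mitsunobu reaction (p-nitrobenzoic acid, PPh3, DIAD), then hydrolyse with LiOH in THF/H2O. Both SN2 displacement and ion-pair collapse should favour the pseudo-axial, trans ester.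

3. **Step 3 (para-Claisen–Cope).** It may stop at the 6-(1,1-dimethylallyl) ortho product or lose the prenyl group.
   Fallback: install the prenyl by cross-coupling. Make 5,7-dimethoxychromone from 2′-hydroxy-4′,6′-dimethoxyacetophenone and DMF-DMA, iodinate at C8 with NIS, and run a Stille coupling with tributyl(3-methylbut-2-enyl)stannane to reach 8.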